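## The problem

Compound 33 is a germacranolide: a cyclodeca-1(10),4-diene fused trans across C6–C7 to an α-methylene-γ-butyrolactone, with an ester oxygen at C8 next to the ring fusion. Germacrane locants are used throughout: C10 bears C14H2OAc, C4 bears the C15 aldehyde, and C11(=C13H2)–C12 is the lactone arm. Both ring alkenes, C1=C10 and C4=C5, are trisubstituted and ring-cis (E by CIP), and each carries an oxidised one-carbon branch trans to the chain. Their geometry must therefore be fixed before the ring exists, because a medium ring offers no reliable way to correct it later. The three stereocentres C6 (R), C7 (R) and C8 (S) are contiguous. Only C6 is conveniently set by an external chiral catalyst, and it should then control C7 (trans lactone) and C8 (7,8-anti). Ten-membered rings close reluctantly, so the ring-forming reaction has to be fast at high dilution and tolerant of everything else in the molecule. Nearly every group is fragile: two α-methylene carbonyl units and an enal are Michael acceptors, the allylic acetate ionises with zerovalent palladium, the 6,12-lactone can migrate to O8 under base, and any 5-alkenylbutenolide intermediate loses C6 by γ-deprotonation. The enabling feature is that C8(O)–C7–C11(=C13H2) is a homoallylic alcohol whose C7 is the β-carbon of the α-methylene lactone. This is the retron of a γ-allylation of a C8 aldehyde by a 3-(metallomethyl)butenolide that already contains C6, C11, C12 and C13.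

## Retrosynthesis

**33 to 29 (acyl C–O bond at O8; C15 oxidation level).** The 2-(hydroxymethyl)acrylate is removed and the enal is taken back to a PMB-protected allylic alcohol. Carrying either group through the ring closure would offer the allylmetal a second aldehyde and two more Michael acceptors, and the C8 hydroxyl does not exist before ring closure in any case. Alcohol 29 therefore has one ester and one carbonyl group fewer than 33. The forward sequence asks for four things: esterification of a hindered secondary alcohol with acid 13 without translactonisation (30), oxidative PMB removal (31), oxidation of the only free allylic alcohol (32), and a final desilylation.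

**29 to 27 (C7–C8; the key cut).** Cutting C7–C8 removes the ten-membered ring and two stereocentres at once and leaves the single stereocentre C6 in bromide–aldehyde 27. The neighbouring cut C6–C7 (2-(bromomethyl)acrylate onto a C6 aldehyde) would leave C8 to be set separately on an open chain and the lactone to be closed afterwards. A lactone C–O cut does not open the carbocycle at all. The forward reaction must favour ring closure over intermolecular allylation, react at the γ-carbon C7, and take the butenolide face anti to C5 through a chair transition state.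

**27 to 24 (functional-group unmasking).** The allylic bromide comes from silyl ether 24 through alcohol 25, and the aldehyde from the dioxolane of bromide 26. The order is fixed: the CBr4/PPh3 pair would olefinate an aldehyde, and the β,γ-unsaturated aldehyde should exist only immediately before it is consumed. Butenolide 24 is a stable, fully protected compound with no reactive carbonyl other than the lactone.

**24 to 22 and 23 (C3–C4, sp3–sp2).** This cut divides the chain into two halves of similar size, each with its alkene geometry already fixed. A C2–C3 cut would require an allyl–allyl coupling with regiochemical ambiguity on both partners. A C4=C5 olefination would need an epimerisable α-oxy aldehyde at C6. A C5–C6 cut would create the stereocentre late on a large fragment. The forward reaction asks for an ester-tolerant alkylzinc (23, from iodide 10) and a stereoretentive coupling with alkenyl iodide 22 that leaves the butenolide alone.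

**22 to 20 and 13 (C7=C11 and the acyl C12–O bond).** The butenolide is opened to acrylate 21, which is the ester of dienol 20 with acid 13. Making the butenolide on the small eastern fragment, before the coupling, avoids a competing seven-membered ring closure onto C1=C10. The alkenyl iodide is inert to metathesis. The forward step is ring-closing metathesis of an α-substituted acrylate.

**20 to 15 and 16 (C4–I, C5–H, C5–C6).** Iodide 20 comes from enynol 18 by hydroxyl-directed trans-hydroalumination and iodination. The free hydroxyl is at C6, so hydride goes to C5 and the iodine ends up on C4 cis to C6, exactly where C3 must be attached. A directed carbomagnesiation would not fit here, because it places the new carbon on the alkyne carbon next to the directing oxygen. Enynol 18 arises from PMB propargyl ether 15 (from propargyl alcohol 14) and acrolein 16 by asymmetric alkynylation, which forms C5–C6 and sets C6. The precursors are two three-carbon commodity compounds.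

**10 to 4 and 5, and 4 to 1 (C9–C10 and C10–C14).** For C1=C10 the directing hydroxyl is at C14, next to the carbon (C10) that needs the new substituent. A copper-catalysed anti-carbomagnesiation of alkynol 4 with Grignard reagent 5 is therefore the matching tool. It gives alcohol 7 with C9 cis to C2 and delivers C8 at the aldehyde oxidation level as a dioxolane. A Wittig reaction with a lactone ylide would give the same geometry but an undifferentiated 1,4-diol after reduction. Acetylation (8), desilylation (9) and iodination (10) follow. Alkynol 4 comes from but-3-yn-1-ol 1 through silyl ether 2 and formaldehyde.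

**13 to 11.** Acid 13 is made from ethyl 2-(hydroxymethyl)acrylate 11 by silylation (12) and saponification. It is used twice, for C11–C13 of the lactone and for the C8 side chain.

## Roads not taken

**Alternative 1:** The cut is the C8–C9 ring bond, with the ten-membered ring derived from an eight-membered one. A tertiary vinyl carbinol made from the isoprene dimer A2 would be converted into its potassium alkoxide. Allylic C9 would then migrate from C6 to the vinyl terminus C8 in an anionic 1,3-shift, giving dienone A1.
- Merits: the ring and both ring-cis alkenes come in a handful of steps from a bulk chemical, with no high-dilution step. In ring construction this road is clearly shorter than the chosen plan, which needs eleven steps in its longest line before the ring closes.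
- Weak points: A1 is achiral and carries no oxygen besides the C6 ketone. C14 and C15 are methyl groups that would have to be oxidised selectively and to different levels. C8 would need oxygenation, C7 would need the three-carbon lactone arm, and three stereocentres, including the absolute configuration, would have to be created on a mobile medium ring. The 1,3-shift itself competes with fragmentation pathways of the alkoxide.
- Comparison: the chosen plan sets against the shorter ring synthesis that its ring closure delivers every oxygen function in place and creates two of the three stereocentres under control of the third.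

**Alternative 2:** The cut is the C1–C6 bond of a cis-fused bicyclic epoxy alcohol. Activation of the C6 alkoxide would trigger a Grob fragmentation: C1–C6 and the epoxide C10–O bond break while C6=O and C1=C10 form, giving dienone A3 with a free C14 hydroxyl.
- Merits: the C1=C10 geometry follows stereospecifically from the relative configuration of a six-membered-ring precursor. C14 emerges oxygenated and differentiated, the C8 stereocentre is already present, and no entropically disfavoured macrocyclisation is needed. For the ring and for C1=C10 this road is at least as secure as the chosen one.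
- Weak points: C15 is still a methyl group on an enone and would need a late allylic oxidation. The lactone would have to be built at C6/C7 from the ketone, and an enolate at C7 has the C8 silyloxy group in the β-position, so elimination threatens. C6 and C7 would be set on the medium ring, and the fragmentation substrate itself needs four stereocentres.
- Comparison: the chosen plan sets against it that C15, the lactone and C7 are in place at the moment of ring closure, and that only one stereocentre has to be made independently.

**Alternative 3:** The cut is C4=C5. A C4 phosphorane stabilised by the C15 formyl group would condense with a C5 aldehyde on the lactone in an intramolecular Wittig reaction, giving A4, which is identical with 32.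
- Merits: this is the latest possible ring closure, one desilylation from 33. The enal geometry is the thermodynamic one, and no stereocentre is formed in the ring closure, so there is no diastereoselectivity risk at that stage. In convergence and endgame economy this road is better than the chosen plan.
- Weak points: the seco compound must already contain C6–C8 with all three stereocentres, the α-methylene lactone and the acrylate, all of which are Michael acceptors for phosphines and ylides. The C5 aldehyde sits α to the lactone oxygen at C6, where it can epimerise and eliminate. Formyl-stabilised ylides are the least reactive Wittig reagents and usually need heat, which favours oligomers over a strained ten-membered ring.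
- Comparison: the chosen plan sets against it ring-closing partners that react at room temperature in water, and a ring closure that itself creates C7 and C8.

Key step: step 18

## Route

Assumption: (R,R)-ProPhenol is taken to deliver (S)-18 in step 10. The sense of induction has to be confirmed on 18 by MTPA ester analysis, and the mirror-image ligand is used if it proves opposite.

Step 1
Reactants: 1 but-3-yn-1-ol
Product: 2 tert-butyl(but-3-yn-1-yloxy)dimethylsilane
Conditions: TBSCl, imidazole, CH2Cl2, 0 °C → rt
Reagents that add atoms: tert-butyldimethylsilyl chloride CC(C)(C)[Si](C)(C)Cl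
Why: Standard silylation of a primary alcohol; the silyl ether masks the future C3 oxygen through the organometallic steps and is the only fluoride-labile group of the western fragment.

Step 2
Reactants: 2 tert-butyl(but-3-yn-1-yloxy)dimethylsilane
Product: 4 5-[(tert-butyldimethylsilyl)oxy]pent-2-yn-1-ol, via lithium acetylide 3 (not isolated)
Conditions: n-BuLi, THF, −78 °C; (CH2O)n, −78 °C → rt; aq. NH4Cl
Reagents that add atoms: paraformaldehyde (formaldehyde) C=O
Why: Hydroxymethylation of a lithium acetylide; C14 enters as the propargylic CH2OH that directs the next step.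

Step 3
Reactants: 4 5-[(tert-butyldimethylsilyl)oxy]pent-2-yn-1-ol; 5 (1,3-dioxolan-2-ylmethyl)magnesium bromide
Product: 7 (E)-5-[(tert-butyldimethylsilyl)oxy]-2-[(1,3-dioxolan-2-yl)methyl]pent-2-en-1-ol, via cyclic alkenylmagnesium alkoxide 6 (not isolated)
Conditions: 5 (3 equiv), CuI (15 mol%), THF, −20 °C → rt; aq. NH4Cl
Reagents that add atoms: none
Why: Copper-catalysed anti-carbomagnesiation of a 2-alkyn-1-ol: the magnesium alkoxide directs the alkyl group to the proximal alkyne carbon C10 and the metal to C1 within the five-membered chelate 6. Protonation with retention then leaves the new CH2 (C9) cis to the C2 chain, which fixes the C1=C10 geometry, and the dioxolane carries C8 at the aldehyde oxidation level.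

Step 4
Reactants: 7 (E)-5-[(tert-butyldimethylsilyl)oxy]-2-[(1,3-dioxolan-2-yl)methyl]pent-2-en-1-ol
Product: 8 (E)-5-[(tert-butyldimethylsilyl)oxy]-2-[(1,3-dioxolan-2-yl)methyl]pent-2-en-1-yl acetate
Conditions: Ac2O, pyridine, DMAP (cat.), CH2Cl2, 0 °C → rt
Reagents that add atoms: acetic anhydride CC(=O)OC(C)=O
Why: Routine acetylation installs the C14 acetate of the target at once; every later reagent (zinc insertion, palladium coupling, metathesis, indium) tolerates an acetate.

Step 5
Reactants: 8 (E)-5-[(tert-butyldimethylsilyl)oxy]-2-[(1,3-dioxolan-2-yl)methyl]pent-2-en-1-yl acetate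
Product: 9 (E)-2-[(1,3-dioxolan-2-yl)methyl]-5-hydroxypent-2-en-1-yl acetate
Conditions: TBAF, AcOH, THF, 0 °C → rt
Reagents that add atoms: none
Why: Buffered fluoride desilylation of a primary silyl ether; the buffer keeps the acetate in place and the dioxolane is inert.

Step 6
Reactants: 9 (E)-2-[(1,3-dioxolan-2-yl)methyl]-5-hydroxypent-2-en-1-yl acetate
Product: 10 (E)-2-[(1,3-dioxolan-2-yl)methyl]-5-iodopent-2-en-1-yl acetate
Conditions: I2, PPh3, imidazole, CH2Cl2, 0 °C → rt
Reagents that add atoms: iodine II
Why: Appel-type iodination of a primary alcohol under near-neutral conditions gives the homoallylic iodide needed for zinc insertion.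

Step 7
Reactants: 11 ethyl 2-(hydroxymethyl)acrylate
Product: 12 ethyl 2-{[(tert-butyldimethylsilyl)oxy]methyl}acrylate
Conditions: TBSCl, imidazole, CH2Cl2, 0 °C → rt
Reagents that add atoms: tert-butyldimethylsilyl chloride CC(C)(C)[Si](C)(C)Cl
Why: Silylation of the primary allylic alcohol prevents self-esterification of the acid made in the next step.

Step 8
Reactants: 12 ethyl 2-{[(tert-butyldimethylsilyl)oxy]methyl}acrylate
Product: 13 2-{[(tert-butyldimethylsilyl)oxy]methyl}acrylic acid
Conditions: LiOH·H2O, THF/H2O, 0 °C → rt; then 1 M HCl to pH 3 at 0 °C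
Reagents that add atoms: lithium hydroxide [Li+].[OH-]
Why: Saponification of the ethyl ester at low temperature, where conjugate addition of hydroxide is slow; brief cold acidification leaves the primary silyl ether intact.

Step 9
Reactants: 14 propargyl alcohol
Product: 15 1-methoxy-4-[(prop-2-yn-1-yloxy)methyl]benzene
Conditions: NaH, PMBCl, n-Bu4NI (cat.), THF, 0 °C → rt
Reagents that add atoms: 4-methoxybenzyl chloride COc1ccc(CCl)cc1
Why: Williamson etherification; the PMB ether protects the future C15 oxygen and is later removed oxidatively in the presence of silyl ether, acetate and both lactone and acrylate esters.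

Step 10
Reactants: 15 1-methoxy-4-[(prop-2-yn-1-yloxy)methyl]benzene; 16 acrolein
Product: 18 (3S)-6-[(4-methoxybenzyl)oxy]hex-1-en-4-yn-3-ol, via alkynyl(methyl)zinc 17 (not isolated)
Conditions: 15 (3 equiv), Me2Zn (3 equiv), (R,R)-ProPhenol (10 mol%), Ph3P=O (20 mol%), toluene, 0 °C; then 16, 0–4 °C; aq. NH4Cl
Reagents that add atoms: none
Why: Catalytic asymmetric alkynylation of an α,β-unsaturated aldehyde: the dinuclear zinc–ProPhenol complex binds the aldehyde and the alkynylzinc 17 and delivers the alkynyl group to one enantiotopic face of acrolein, forming C5–C6 and setting C6. The descriptor is S here and becomes R from 24 onwards only because the CIP priorities change.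

Step 11
Reactants: 18 (3S)-6-[(4-methoxybenzyl)oxy]hex-1-en-4-yn-3-ol
Product: 20 (3S,4Z)-5-iodo-6-[(4-methoxybenzyl)oxy]hexa-1,4-dien-3-ol, via cyclic alkenylaluminate 19 (not isolated)
Conditions: NaAlH2(OCH2CH2OMe)2, THF, 0 °C; EtOAc; then I2, −78 → 0 °C; aq. potassium sodium tartrate
Reagents that add atoms: iodine II
Why: Hydroxyl-directed trans-hydroalumination of a propargylic alcohol delivers hydride to C5 and aluminium to C4 in the five-membered aluminate 19, and iodinolysis proceeds with retention. Iodine is thus cis to C6 and marks the site and geometry for C3; low temperature suppresses elimination of the C15 ether to an allene.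

Step 12
Reactants: 20 (3S,4Z)-5-iodo-6-[(4-methoxybenzyl)oxy]hexa-1,4-dien-3-ol; 13 2-{[(tert-butyldimethylsilyl)oxy]methyl}acrylic acid
Product: 21 (3S,4Z)-5-iodo-6-[(4-methoxybenzyl)oxy]hexa-1,4-dien-3-yl 2-{[(tert-butyldimethylsilyl)oxy]methyl}acrylate
Conditions: 13, DCC, DMAP (cat.), CH2Cl2, 0 °C → rt
Reagents that add atoms: none
Why: Steglich esterification at oxygen, so C6 is untouched; it brings in C11, C12 and C13 of the lactone.

Step 13
Reactants: 21 (3S,4Z)-5-iodo-6-[(4-methoxybenzyl)oxy]hexa-1,4-dien-3-yl 2-{[(tert-butyldimethylsilyl)oxy]methyl}acrylate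
Product: 22 (S)-3-{[(tert-butyldimethylsilyl)oxy]methyl}-5-{(Z)-2-iodo-3-[(4-methoxybenzyl)oxy]prop-1-en-1-yl}furan-2(5H)-one
Conditions: second-generation Grubbs catalyst (H2IMes)(PCy3)Cl2Ru=CHPh (5 mol%), toluene (5 mM), 80 °C
Reagents that add atoms: none
Why: Ring-closing metathesis between the vinyl group and the α-substituted acrylate gives the butenolide with loss of ethene. The iodoalkene does not take part, and the neutral conditions do not endanger the acidic C6–H.

Step 14
Reactants: 10 (E)-2-[(1,3-dioxolan-2-yl)methyl]-5-iodopent-2-en-1-yl acetate; 22 (S)-3-{[(tert-butyldimethylsilyl)oxy]methyl}-5-{(Z)-2-iodo-3-[(4-methoxybenzyl)oxy]prop-1-en-1-yl}furan-2(5H)-one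
Product: 24 (2E,6E)-7-[(R)-4-{[(tert-butyldimethylsilyl)oxy]methyl}-5-oxo-2,5-dihydrofuran-2-yl]-2-[(1,3-dioxolan-2-yl)methyl]-6-{[(4-methoxybenzyl)oxy]methyl}hepta-2,6-dien-1-yl acetate, via alkylzinc iodide 23 (not isolated)
Conditions: 10, Zn dust (activated with BrCH2CH2Br/TMSCl), LiCl, THF, 35 °C; then 22, Pd(OAc)2 (5 mol%), SPhos (10 mol%), THF, rt
Reagents that add atoms: none
Why: Negishi coupling of a functionalised primary alkylzinc iodide with an alkenyl iodide forms C3–C4 with retention of the alkene geometry, so C3 ends up cis to C6. Organozinc reagents tolerate the acetate, the acetal and the lactone, and oxidative addition into the C–I bond is far faster than ionisation of the allylic C–O bonds.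

Step 15
Reactants: 24 (2E,6E)-7-[(R)-4-{[(tert-butyldimethylsilyl)oxy]methyl}-5-oxo-2,5-dihydrofuran-2-yl]-2-[(1,3-dioxolan-2-yl)methyl]-6-{[(4-methoxybenzyl)oxy]methyl}hepta-2,6-dien-1-yl acetate
Product: 25 (2E,6E)-2-[(1,3-dioxolan-2-yl)methyl]-7-[(R)-4-(hydroxymethyl)-5-oxo-2,5-dihydrofuran-2-yl]-6-{[(4-methoxybenzyl)oxy]methyl}hepta-2,6-dien-1-yl acetate
Conditions: HF·pyridine, pyridine, THF, 0 °C → rt
Reagents that add atoms: none
Why: Desilylation under weakly acidic conditions; basic fluoride is avoided because the butenolide C6–H is γ-acidic and deprotonation would racemise C6.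

Step 16
Reactants: 25 (2E,6E)-2-[(1,3-dioxolan-2-yl)methyl]-7-[(R)-4-(hydroxymethyl)-5-oxo-2,5-dihydrofuran-2-yl]-6-{[(4-methoxybenzyl)oxy]methyl}hepta-2,6-dien-1-yl acetate
Product: 26 (2E,6E)-7-[(R)-4-(bromomethyl)-5-oxo-2,5-dihydrofuran-2-yl]-2-[(1,3-dioxolan-2-yl)methyl]-6-{[(4-methoxybenzyl)oxy]methyl}hepta-2,6-dien-1-yl acetate
Conditions: CBr4, PPh3, CH2Cl2, −20 → 0 °C
Reagents that add atoms: carbon tetrabromide BrC(Br)(Br)Br
Why: Appel bromination of the primary allylic alcohol under neutral conditions; it is placed before the aldehyde is unveiled because this reagent pair would olefinate an aldehyde.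

Step 17
Reactants: 26 (2E,6E)-7-[(R)-4-(bromomethyl)-5-oxo-2,5-dihydrofuran-2-yl]-2-[(1,3-dioxolan-2-yl)methyl]-6-{[(4-methoxybenzyl)oxy]methyl}hepta-2,6-dien-1-yl acetate
Product: 27 (2E,6E)-7-[(R)-4-(bromomethyl)-5-oxo-2,5-dihydrofuran-2-yl]-6-{[(4-methoxybenzyl)oxy]methyl}-2-(2-oxoethyl)hepta-2,6-dien-1-yl acetate
Conditions: TsOH·H2O (0.2 equiv), acetone/H2O (10:1), rt → 40 °C
Reagents that add atoms: water O
Why: Acid-catalysed acetal hydrolysis (transacetalisation to acetone) with a non-nucleophilic acid, so the allylic bromide is not exchanged. The β,γ-unsaturated aldehyde is used at once without chromatography to avoid migration of C1=C10 into conjugation.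

Step 18
Reactants: 27 (2E,6E)-7-[(R)-4-(bromomethyl)-5-oxo-2,5-dihydrofuran-2-yl]-6-{[(4-methoxybenzyl)oxy]methyl}-2-(2-oxoethyl)hepta-2,6-dien-1-yl acetate
Product: 29 [(3aR,4S,6E,10E,11aR)-4-hydroxy-10-{[(4-methoxybenzyl)oxy]methyl}-3-methylidene-2-oxo-2,3,3a,4,5,8,9,11a-octahydrocyclodeca[b]furan-6-yl]methyl acetate, via allylindium dibromide 28 (not isolated)
Conditions: In powder (4 equiv), THF/H2O (3:1), rt, slow addition of 27 to 1 mM final concentration
Reagents that add atoms: none
Why: Zerovalent indium inserts into the allylic C13–Br bond of 27 to give allylindium 28, which adds through its γ-carbon C7 to the C8 aldehyde with allylic transposition, so that C7–C8, the exocyclic C11=C13 alkene and the carbocycle form in one event. The closest known reactions are the indium- or zinc-mediated γ-allylation of aldehydes by 3-(bromomethyl)furan-2(5H)-ones, which gives β-(hydroxyalkyl)-α-methylene-γ-butyrolactones, and Barbier-type closures of ten-membered rings from 2-(bromomethyl)acrylates. The ten-membered ring is closed by a 10-exo-trig addition to the aldehyde carbon, the carbonyl oxygen staying outside the ring; no other ring is formed. C7 is controlled by C6: the new bond is expected on the butenolide face opposite the C5 substituent, which gives the trans-fused lactone (7R). C8 is controlled by the closed six-membered chair transition state (In, O, C8, C7, C11, C13): C6 is locked trans to C13 on the C7=C11 bond, so with the aldehyde chain equatorial the 7,8-anti product (8S) should result. The step needs γ- over α-attack, which the chair secures, and ring closure over intermolecular allylation, which slow addition at about 1 mM and the bend imposed on the tether by the two ring-cis alkenes should favour. The neutral aqueous medium should leave the acetate, the PMB ether and the β,γ-unsaturated aldehyde untouched until it reacts.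

Step 19
Reactants: 29 [(3aR,4S,6E,10E,11aR)-4-hydroxy-10-{[(4-methoxybenzyl)oxy]methyl}-3-methylidene-2-oxo-2,3,3a,4,5,8,9,11a-octahydrocyclodeca[b]furan-6-yl]methyl acetate; 13 2-{[(tert-butyldimethylsilyl)oxy]methyl}acrylic acid
Product: 30 (3aR,4S,6E,10E,11aR)-6-(acetoxymethyl)-10-{[(4-methoxybenzyl)oxy]methyl}-3-methylidene-2-oxo-2,3,3a,4,5,8,9,11a-octahydrocyclodeca[b]furan-4-yl 2-{[(tert-butyldimethylsilyl)oxy]methyl}acrylate
Conditions: 13, DCC, DMAP, CH2Cl2, 0 °C → rt
Reagents that add atoms: none
Why: Steglich esterification of the C8 hydroxyl with retention at C8; acylating first blocks migration of the lactone from O6 to O8 in the later steps.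

Step 20
Reactants: 30 (3aR,4S,6E,10E,11aR)-6-(acetoxymethyl)-10-{[(4-methoxybenzyl)oxy]methyl}-3-methylidene-2-oxo-2,3,3a,4,5,8,9,11a-octahydrocyclodeca[b]furan-4-yl 2-{[(tert-butyldimethylsilyl)oxy]methyl}acrylate
Product: 31 (3aR,4S,6E,10E,11aR)-6-(acetoxymethyl)-10-(hydroxymethyl)-3-methylidene-2-oxo-2,3,3a,4,5,8,9,11a-octahydrocyclodeca[b]furan-4-yl 2-{[(tert-butyldimethylsilyl)oxy]methyl}acrylate
Conditions: DDQ, CH2Cl2/pH 7 buffer (10:1), 0 °C → rt
Reagents that add atoms: none
Why: Oxidative cleavage of the PMB ether by hydride abstraction and hydrolysis of the oxocarbenium ion; silyl ether, acetate and both α-methylene carbonyl units are inert to DDQ.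

Step 21
Reactants: 31 (3aR,4S,6E,10E,11aR)-6-(acetoxymethyl)-10-(hydroxymethyl)-3-methylidene-2-oxo-2,3,3a,4,5,8,9,11a-octahydrocyclodeca[b]furan-4-yl 2-{[(tert-butyldimethylsilyl)oxy]methyl}acrylate
Product: 32 (3aR,4S,6E,10E,11aR)-6-(acetoxymethyl)-10-formyl-3-methylidene-2-oxo-2,3,3a,4,5,8,9,11a-octahydrocyclodeca[b]furan-4-yl 2-{[(tert-butyldimethylsilyl)oxy]methyl}acrylate
Conditions: MnO2 (activated, excess), CH2Cl2, rt
Reagents that add atoms: none
Why: Chemoselective allylic oxidation of the only free allylic alcohol; the enal is formed in its thermodynamically preferred geometry (C15 trans to C6), so no isomerisation is expected.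

Step 22
Reactants: 32 (3aR,4S,6E,10E,11aR)-6-(acetoxymethyl)-10-formyl-3-methylidene-2-oxo-2,3,3a,4,5,8,9,11a-octahydrocyclodeca[b]furan-4-yl 2-{[(tert-butyldimethylsilyl)oxy]methyl}acrylate
Product: 33 (3aR,4S,6E,10E,11aR)-6-(acetoxymethyl)-10-formyl-3-methylidene-2-oxo-2,3,3a,4,5,8,9,11a-octahydrocyclodeca[b]furan-4-yl 2-(hydroxymethyl)acrylate
Conditions: HF·pyridine, pyridine, THF, 0 °C → rt
Reagents that add atoms: none
Why: Desilylation under buffered, weakly acidic conditions releases the side-chain alcohol without touching the acetate, the enal or the two Michael acceptors.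

## Compound list

1 | but-3-yn-1-ol | C#CCCO | starting material
2 | tert-butyl(but-3-yn-1-yloxy)dimethylsilane | C#CCCO[Si](C)(C)C(C)(C)C | intermediate
3 | lithium 4-[(tert-butyldimethylsilyl)oxy]but-1-yn-1-ide (formed in situ) | [Li]C#CCCO[Si](C)(C)C(C)(C)C | intermediate
4 | 5-[(tert-butyldimethylsilyl)oxy]pent-2-yn-1-ol | OCC#CCCO[Si](C)(C)C(C)(C)C | intermediate
5 | (1,3-dioxolan-2-ylmethyl)magnesium bromide | Br[Mg]CC1OCCO1 | starting material
6 | 3-{2-[(tert-butyldimethylsilyl)oxy]ethyl}-4-[(1,3-dioxolan-2-yl)methyl]-2,5-dihydro-1,2-oxamagnesole (cyclic alkenylmagnesium alkoxide, formed in situ) | [Mg]1OCC(CC2OCCO2)=C1CCO[Si](C)(C)C(C)(C)C | intermediate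
7 | (E)-5-[(tert-butyldimethylsilyl)oxy]-2-[(1,3-dioxolan-2-yl)methyl]pent-2-en-1-ol | OC/C(CC1OCCO1)=C/CCO[Si](C)(C)C(C)(C)C | intermediate
8 | (E)-5-[(tert-butyldimethylsilyl)oxy]-2-[(1,3-dioxolan-2-yl)methyl]pent-2-en-1-yl acetate | CC(=O)OC/C(CC1OCCO1)=C/CCO[Si](C)(C)C(C)(C)C | intermediate
9 | (E)-2-[(1,3-dioxolan-2-yl)methyl]-5-hydroxypent-2-en-1-yl acetate | CC(=O)OC/C(CC1OCCO1)=C/CCO | intermediate
10 | (E)-2-[(1,3-dioxolan-2-yl)methyl]-5-iodopent-2-en-1-yl acetate | CC(=O)OC/C(CC1OCCO1)=C/CCI | intermediate
11 | ethyl 2-(hydroxymethyl)acrylate | C=C(CO)C(=O)OCC | starting material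
12 | ethyl 2-{[(tert-butyldimethylsilyl)oxy]methyl}acrylate | C=C(CO[Si](C)(C)C(C)(C)C)C(=O)OCC | intermediate
13 | 2-{[(tert-butyldimethylsilyl)oxy]methyl}acrylic acid | C=C(CO[Si](C)(C)C(C)(C)C)C(=O)O | intermediate
14 | propargyl alcohol | C#CCO | starting material
15 | 1-methoxy-4-[(prop-2-yn-1-yloxy)methyl]benzene | C#CCOCc1ccc(OC)cc1 | intermediate
16 | acrolein | C=CC=O | starting material
17 | methyl{3-[(4-methoxybenzyl)oxy]prop-1-yn-1-yl}zinc (formed in situ) | C[Zn]C#CCOCc1ccc(OC)cc1 | intermediate
18 | (3S)-6-[(4-methoxybenzyl)oxy]hex-1-en-4-yn-3-ol | C=C[C@H](O)C#CCOCc1ccc(OC)cc1 | intermediate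
19 | sodium cyclic alkenylaluminate: five-membered ring Al–O–C6–C5=C4 with Al on C4 and two 2-methoxyethoxy ligands (formed in situ) | C=C[C@@H]1O[Al-](OCCOC)(OCCOC)C(COCc2ccc(OC)cc2)=C1.[Na+] | intermediate
20 | (3S,4Z)-5-iodo-6-[(4-methoxybenzyl)oxy]hexa-1,4-dien-3-ol | C=C[C@H](O)/C=C(\I)COCc1ccc(OC)cc1 | intermediate
21 | (3S,4Z)-5-iodo-6-[(4-methoxybenzyl)oxy]hexa-1,4-dien-3-yl 2-{[(tert-butyldimethylsilyl)oxy]methyl}acrylate | C=C[C@H](OC(=O)C(=C)CO[Si](C)(C)C(C)(C)C)/C=C(\I)COCc1ccc(OC)cc1 | intermediate
22 | (S)-3-{[(tert-butyldimethylsilyl)oxy]methyl}-5-{(Z)-2-iodo-3-[(4-methoxybenzyl)oxy]prop-1-en-1-yl}furan-2(5H)-one | O=C1O[C@H](/C=C(\I)COCc2ccc(OC)cc2)C=C1CO[Si](C)(C)C(C)(C)C | intermediate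
23 | [(E)-4-(acetoxymethyl)-5-(1,3-dioxolan-2-yl)pent-3-en-1-yl]zinc iodide (formed in situ) | CC(=O)OC/C(CC1OCCO1)=C/CC[Zn]I | intermediate
24 | (2E,6E)-7-[(R)-4-{[(tert-butyldimethylsilyl)oxy]methyl}-5-oxo-2,5-dihydrofuran-2-yl]-2-[(1,3-dioxolan-2-yl)methyl]-6-{[(4-methoxybenzyl)oxy]methyl}hepta-2,6-dien-1-yl acetate | O=C1O[C@H](/C=C(COCc2ccc(OC)cc2)\CC/C=C(COC(C)=O)\CC2OCCO2)C=C1CO[Si](C)(C)C(C)(C)C | intermediate
25 | (2E,6E)-2-[(1,3-dioxolan-2-yl)methyl]-7-[(R)-4-(hydroxymethyl)-5-oxo-2,5-dihydrofuran-2-yl]-6-{[(4-methoxybenzyl)oxy]methyl}hepta-2,6-dien-1-yl acetate | O=C1O[C@H](/C=C(COCc2ccc(OC)cc2)\CC/C=C(COC(C)=O)\CC2OCCO2)C=C1CO | intermediate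
26 | (2E,6E)-7-[(R)-4-(bromomethyl)-5-oxo-2,5-dihydrofuran-2-yl]-2-[(1,3-dioxolan-2-yl)methyl]-6-{[(4-methoxybenzyl)oxy]methyl}hepta-2,6-dien-1-yl acetate | O=C1O[C@H](/C=C(COCc2ccc(OC)cc2)\CC/C=C(COC(C)=O)\CC2OCCO2)C=C1CBr | intermediate
27 | (2E,6E)-7-[(R)-4-(bromomethyl)-5-oxo-2,5-dihydrofuran-2-yl]-6-{[(4-methoxybenzyl)oxy]methyl}-2-(2-oxoethyl)hepta-2,6-dien-1-yl acetate | O=C1O[C@H](/C=C(COCc2ccc(OC)cc2)\CC/C=C(COC(C)=O)\CC=O)C=C1CBr | intermediate
28 | allylindium dibromide of 27 (InBr2 on C13; drawn as the monoallyl species of the sesquibromide equilibrium; formed in situ) | Br[In](Br)CC1=C[C@@H](/C=C(COCc2ccc(OC)cc2)\CC/C=C(COC(C)=O)\CC=O)OC1=O | intermediate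
29 | [(3aR,4S,6E,10E,11aR)-4-hydroxy-10-{[(4-methoxybenzyl)oxy]methyl}-3-methylidene-2-oxo-2,3,3a,4,5,8,9,11a-octahydrocyclodeca[b]furan-6-yl]methyl acetate | O[C@H]1C/C(COC(C)=O)=C\CC/C(COCc3ccc(OC)cc3)=C\[C@H]2OC(=O)C(=C)[C@H]12 | intermediate
30 | (3aR,4S,6E,10E,11aR)-6-(acetoxymethyl)-10-{[(4-methoxybenzyl)oxy]methyl}-3-methylidene-2-oxo-2,3,3a,4,5,8,9,11a-octahydrocyclodeca[b]furan-4-yl 2-{[(tert-butyldimethylsilyl)oxy]methyl}acrylate | C=C(CO[Si](C)(C)C(C)(C)C)C(=O)O[C@H]1C/C(COC(C)=O)=C\CC/C(COCc3ccc(OC)cc3)=C\[C@H]2OC(=O)C(=C)[C@H]12 | intermediate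
31 | (3aR,4S,6E,10E,11aR)-6-(acetoxymethyl)-10-(hydroxymethyl)-3-methylidene-2-oxo-2,3,3a,4,5,8,9,11a-octahydrocyclodeca[b]furan-4-yl 2-{[(tert-butyldimethylsilyl)oxy]methyl}acrylate | C=C(CO[Si](C)(C)C(C)(C)C)C(=O)O[C@H]1C/C(COC(C)=O)=C\CC/C(CO)=C\[C@H]2OC(=O)C(=C)[C@H]12 | intermediate
32 | (3aR,4S,6E,10E,11aR)-6-(acetoxymethyl)-10-formyl-3-methylidene-2-oxo-2,3,3a,4,5,8,9,11a-octahydrocyclodeca[b]furan-4-yl 2-{[(tert-butyldimethylsilyl)oxy]methyl}acrylate | C=C(CO[Si](C)(C)C(C)(C)C)C(=O)O[C@H]1C/C(COC(C)=O)=C\CC/C(C=O)=C\[C@H]2OC(=O)C(=C)[C@H]12 | intermediate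
33 | (3aR,4S,6E,10E,11aR)-6-(acetoxymethyl)-10-formyl-3-methylidene-2-oxo-2,3,3a,4,5,8,9,11a-octahydrocyclodeca[b]furan-4-yl 2-(hydroxymethyl)acrylate | C=C(CO)C(=O)O[C@H]1C/C(COC(C)=O)=C\CC/C(C=O)=C\[C@H]2OC(=O)C(=C)[C@H]12 | target

## Step count and least certain steps

Total step count: 22. Longest linear sequence: 15 steps (steps 1–6, then 14–22). The eastern branch (steps 9–13) and the acid branch (steps 7–8) are shorter.

**Step 18 (key step).** The most likely failures are intermolecular allylation at the metal surface outrunning closure of the ten-membered ring, and loss of facial control if the tether cannot reach C7 from the face anti to C5 or forces a boat-like transition state, giving a cis lactone or the 7,8-syn isomer. The fallback replaces the transient allylindium by an isolable allylboron reagent that can be diluted at will and reacts only through a closed chair. It sets out from 26 and comes back at 29.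
- Borylation of 26 with B2pin2 under zerovalent-palladium catalysis (Pd2(dba)3, toluene, rt) would give (2E,6E)-2-[(1,3-dioxolan-2-yl)methyl]-6-{[(4-methoxybenzyl)oxy]methyl}-7-{(R)-5-oxo-4-[(4,4,5,5-tetramethyl-1,3,2-dioxaborolan-2-yl)methyl]-2,5-dihydrofuran-2-yl}hepta-2,6-dien-1-yl acetate F1.
- Hydrolysis of the dioxolane as in step 17 would give (2E,6E)-6-{[(4-methoxybenzyl)oxy]methyl}-2-(2-oxoethyl)-7-{(R)-5-oxo-4-[(4,4,5,5-tetramethyl-1,3,2-dioxaborolan-2-yl)methyl]-2,5-dihydrofuran-2-yl}hepta-2,6-dien-1-yl acetate F2.
- F2 would be cyclised in toluene at high dilution, thermally or with Sc(OTf)3, and the borate hydrolysed on work-up to 29.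

**Step 3.** The most likely failures are fragmentation of the β-alkoxy Grignard reagent 5 and incomplete carbometalation at the temperature an internal alkynol needs. The fallback separates hydrometalation from C–C bond formation. It sets out from 4 and comes back at 7.
- Hydroxyl-directed trans-hydrostannation (Bu3SnH, [Cp*RuCl]4, CH2Cl2) should give (Z)-5-[(tert-butyldimethylsilyl)oxy]-2-(tributylstannyl)pent-2-en-1-ol F3.
- Iodine converts F3 with retention into (Z)-5-[(tert-butyldimethylsilyl)oxy]-2-iodopent-2-en-1-ol F4.
- Negishi coupling of F4 with (1,3-dioxolan-2-ylmethyl)zinc bromide F5 (from 5 and ZnBr2; Pd(OAc)2, SPhos, THF) gives 7.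

**Step 10.** The most likely failures are polymerisation or conjugate addition of acrolein and modest enantioselectivity with so small an aldehyde. The fallback replaces asymmetric catalysis by resolution. It sets out from 15 and 16 and comes back at 18.
- Addition of the lithium acetylide of 15 (n-BuLi, THF, −78 °C) to 16 gives rac-6-[(4-methoxybenzyl)oxy]hex-1-en-4-yn-3-ol F6.
- Lipase-catalysed acyl transfer (Candida antarctica lipase B, vinyl acetate) is expected, by the usual size rule for secondary alcohols, to acylate the R enantiomer to (3R)-6-[(4-methoxybenzyl)oxy]hex-1-en-4-yn-3-yl acetate F7 and leave (S)-18, which is separated by chromatography.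

**Step 14.** The most likely failures are ionisation of the allylic C–O bonds (lactone C6–O, acetate C14–O) by zerovalent palladium once the iodide is consumed, and partial loss of the C1=C10 geometry if the homoallylic radical formed during zinc insertion closes reversibly to a cyclopropylcarbinyl radical. The fallback changes the order of events so that no allylic leaving group sits at C6 during the coupling. It sets out from 20 and 23 and comes back at 24.
- Coupling 23 with the free alcohol 20 (Pd(OAc)2, SPhos, excess 23) gives (2E,6E,8S)-2-[(1,3-dioxolan-2-yl)methyl]-8-hydroxy-6-{[(4-methoxybenzyl)oxy]methyl}deca-2,6,9-trien-1-yl acetate F8.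
- Esterification with 13 (DCC, DMAP) gives (3S,4E,8E)-9-(acetoxymethyl)-10-(1,3-dioxolan-2-yl)-5-{[(4-methoxybenzyl)oxy]methyl}deca-1,4,8-trien-3-yl 2-{[(tert-butyldimethylsilyl)oxy]methyl}acrylate F9.
- Ring-closing metathesis as in step 13 gives 24.

**Step 17.** The most likely failures are migration of C1=C10 into conjugation with the new aldehyde under the acid needed to open a dioxolane, and solvolysis of the allylic bromide. The fallback changes the mask before it is removed. It sets out from 26 and comes back at 27.
- Anhydrous acetal exchange (HC(OMe)3, MeOH, PPTS), in which no free aldehyde is present, gives (2E,6E)-7-[(R)-4-(bromomethyl)-5-oxo-2,5-dihydrofuran-2-yl]-2-(2,2-dimethoxyethyl)-6-{[(4-methoxybenzyl)oxy]methyl}hepta-2,6-dien-1-yl acetate F10.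
- The far more labile dimethyl acetal is then cleaved near neutrality (LiBF4, wet MeCN, rt) to 27.

## Further compounds

F1 | step 18 | (2E,6E)-2-[(1,3-dioxolan-2-yl)methyl]-6-{[(4-methoxybenzyl)oxy]methyl}-7-{(R)-5-oxo-4-[(4,4,5,5-tetramethyl-1,3,2-dioxaborolan-2-yl)methyl]-2,5-dihydrofuran-2-yl}hepta-2,6-dien-1-yl acetate | O=C1O[C@H](/C=C(COCc2ccc(OC)cc2)\CC/C=C(COC(C)=O)\CC2OCCO2)C=C1CB1OC(C)(C)C(C)(C)O1
F2 | step 18 | (2E,6E)-6-{[(4-methoxybenzyl)oxy]methyl}-2-(2-oxoethyl)-7-{(R)-5-oxo-4-[(4,4,5,5-tetramethyl-1,3,2-dioxaborolan-2-yl)methyl]-2,5-dihydrofuran-2-yl}hepta-2,6-dien-1-yl acetate | O=C1O[C@H](/C=C(COCc2ccc(OC)cc2)\CC/C=C(COC(C)=O)\CC=O)C=C1CB1OC(C)(C)C(C)(C)O1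
F3 | step 3 | (Z)-5-[(tert-butyldimethylsilyl)oxy]-2-(tributylstannyl)pent-2-en-1-ol | OC/C(=C/CCO[Si](C)(C)C(C)(C)C)[Sn](CCCC)(CCCC)CCCC
F4 | step 3 | (Z)-5-[(tert-butyldimethylsilyl)oxy]-2-iodopent-2-en-1-ol | OC/C(I)=C/CCO[Si](C)(C)C(C)(C)C
F5 | step 3 | (1,3-dioxolan-2-ylmethyl)zinc bromide | Br[Zn]CC1OCCO1
F6 | step 10 | rac-6-[(4-methoxybenzyl)oxy]hex-1-en-4-yn-3-ol | C=CC(O)C#CCOCc1ccc(OC)cc1
F7 | step 10 | (3R)-6-[(4-methoxybenzyl)oxy]hex-1-en-4-yn-3-yl acetate | C=C[C@@H](OC(C)=O)C#CCOCc1ccc(OC)cc1
F8 | step 14 | (2E,6E,8S)-2-[(1,3-dioxolan-2-yl)methyl]-8-hydroxy-6-{[(4-methoxybenzyl)oxy]methyl}deca-2,6,9-trien-1-yl acetate | C=C[C@H](O)/C=C(COCc1ccc(OC)cc1)\CC/C=C(COC(C)=O)\CC1OCCO1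
F9 | step 14 | (3S,4E,8E)-9-(acetoxymethyl)-10-(1,3-dioxolan-2-yl)-5-{[(4-methoxybenzyl)oxy]methyl}deca-1,4,8-trien-3-yl 2-{[(tert-butyldimethylsilyl)oxy]methyl}acrylate | C=C[C@H](OC(=O)C(=C)CO[Si](C)(C)C(C)(C)C)/C=C(COCc1ccc(OC)cc1)\CC/C=C(COC(C)=O)\CC1OCCO1
F10 | step 17 | (2E,6E)-7-[(R)-4-(bromomethyl)-5-oxo-2,5-dihydrofuran-2-yl]-2-(2,2-dimethoxyethyl)-6-{[(4-methoxybenzyl)oxy]methyl}hepta-2,6-dien-1-yl acetate | O=C1O[C@H](/C=C(COCc2ccc(OC)cc2)\CC/C=C(COC(C)=O)\CC(OC)OC)C=C1CBr
A1 | alternative 1 | (2Z,6Z)-3,7-dimethylcyclodeca-2,6-dien-1-one | O=C1/C=C(C)\CC/C=C(C)\CCC1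
A2 | alternative 1 | (1Z,5Z)-1,5-dimethylcycloocta-1,5-diene | C/C1=C/CC/C(C)=C\CC1
A3 | alternative 2 | (2Z,6E,9S)-9-[(tert-butyldimethylsilyl)oxy]-7-(hydroxymethyl)-3-methylcyclodeca-2,6-dien-1-one | O=C1/C=C(C)\CC/C=C(CO)\C[C@H](O[Si](C)(C)C(C)(C)C)C1
A4 | alternative 3 | (3aR,4S,6E,10E,11aR)-6-(acetoxymethyl)-10-formyl-3-methylidene-2-oxo-2,3,3a,4,5,8,9,11a-octahydrocyclodeca[b]furan-4-yl 2-{[(tert-butyldimethylsilyl)oxy]methyl}acrylate | C=C(CO[Si](C)(C)C(C)(C)C)C(=O)O[C@H]1C/C(COC(C)=O)=C\CC/C(C=O)=C\[C@H]2OC(=O)C(=C)[C@H]12
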